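**Retrosynthetic overview**

1. Target 23 comes from its bis-TOM ether 22 by fluoride cleavage of the two silyloxymethyl acetals on the benzylic oxygens O7 and O7′.
2. 22 comes from dihalide 9 and the arm alcohols 18 and 20. The strategy rests on the two aryl ether links C4(ring B)–O–C8 and C4(ring C)–O–C8′: each is made on the aryl side by palladium-catalysed C–O coupling (bromide first, chloride second), so the secondary carbons C8 (S) and C8′ (R) are never touched.
3. 9 comes from hemiketal 8 (ionic hydrogenation sets C2), and 8 from lactone 5 plus the ring B aryllithium. 5 comes from syn-crotylboration of 4-chloro-3-methoxybenzaldehyde (C4, C5), hydroboration, oxidative lactonisation and trans-methylation (C3).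
4. 18 comes from ethyl (S)-lactate (C8) through an aryl ketone and chelation-controlled reduction (C7); 20 comes from 18 by Mitsunobu inversion at C8.
5. Ring order: the oxolane is the only ring built, first as the γ-lactone (step 3), then reduced to the cyclic ether (step 6); the four benzene rings are bought.

Key step: step 15

Remark on labels: ring B is the aryl on oxolane C2 and carries the erythro arm (C7, C8); ring C is the aryl on oxolane C5 and carries the threo arm (C7′, C8′); TOM = [tri(propan-2-yl)silyl]oxymethyl.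

Remark on the chemistry (assumption): the benzylic oxygens are carried as TOM acetals, not as plain silyl ethers, because a silyl group on O7 could shift to the neighbouring O8 alkoxide under Cs2CO3 at 80–110 °C and scramble the coupling site; the acetal cannot shift and still leaves with Bu4NF.

**Route**

Step 1
Reactants: 1 4-chloro-3-methoxybenzaldehyde
Product: 2 (1R,2S)-1-(4-chloro-3-methoxyphenyl)-2-methylbut-3-en-1-ol
Conditions: (Z)-but-2-ene, KOt-Bu, n-BuLi, THF, −78 to −45 °C; (+)-Ipc2BOMe, −78 °C; BF3·OEt2; then 1, −78 °C; NaOH, H2O2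
Reagents that add atoms: (Z)-but-2-ene, C/C=C\C
Why: Brown crotylboration through a closed chair transition state, in which the Z-crotyl geometry sets the 1,2-syn relationship and the isopinocampheyl groups from (−)-α-pinene direct attack to the re face of the aldehyde, should give the 1R,2S alcohol.

Step 2
Reactants: 2 (1R,2S)-1-(4-chloro-3-methoxyphenyl)-2-methylbut-3-en-1-ol
Product: 3 (1R,2S)-1-(4-chloro-3-methoxyphenyl)-2-methylbutane-1,4-diol
Conditions: 9-BBN, THF, 0 °C to rt; then NaOH, H2O2, 0 °C
Reagents that add atoms: hydrogen peroxide, OO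
Why: Anti-Markovnikov hydroboration–oxidation of the terminal alkene with the bulky borane should give the primary alcohol without touching either stereocentre or the aryl chloride.

Step 3
Reactants: 3 (1R,2S)-1-(4-chloro-3-methoxyphenyl)-2-methylbutane-1,4-diol
Product: 4 (4S,5R)-5-(4-chloro-3-methoxyphenyl)-4-methyloxolan-2-one
Conditions: TEMPO (cat.), PhI(OAc)2, CH2Cl2, rt
Reagents that add atoms: none
Why: Oxidative lactonisation of a 1,4-diol, in which the primary alcohol is oxidised to the aldehyde, closes to the lactol and is oxidised on to the γ-lactone faster than the hindered benzylic alcohol reacts.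

Step 4
Reactants: 4 (4S,5R)-5-(4-chloro-3-methoxyphenyl)-4-methyloxolan-2-one
Product: 5 (3S,4S,5R)-5-(4-chloro-3-methoxyphenyl)-3,4-dimethyloxolan-2-one
Conditions: LiN(SiMe3)2, THF, −78 °C; MeI, −78 °C
Reagents that add atoms: iodomethane, CI
Why: Kinetic lithium enolate alkylation, in which methyl iodide should enter from the face opposite the cis-disposed C4 methyl and C5 aryl groups and so set C3 (S) trans to C4.

Step 5
Reactants: 6 1-bromo-4-iodo-2-methoxybenzene; 5 (3S,4S,5R)-5-(4-chloro-3-methoxyphenyl)-3,4-dimethyloxolan-2-one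
Product: 8 (3S,4S,5R)-2-(4-bromo-3-methoxyphenyl)-5-(4-chloro-3-methoxyphenyl)-3,4-dimethyloxolan-2-ol (anomer mixture), via (4-bromo-3-methoxyphenyl)lithium 7 (not isolated)
Conditions: 6, n-BuLi (1.0 equiv), THF, −78 °C; then 5, −78 °C; AcOH, −78 °C
Reagents that add atoms: none
Why: Iodine–lithium exchange is far faster than bromine–lithium exchange at −78 °C, and the aryllithium should add once to the lactone carbonyl because the lithium hemiketal alkoxide is stable at that temperature (aryllithium addition to a lactone).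

Step 6
Reactants: 8 (3S,4S,5R)-2-(4-bromo-3-methoxyphenyl)-5-(4-chloro-3-methoxyphenyl)-3,4-dimethyloxolan-2-ol
Product: 9 (2S,3S,4S,5R)-2-(4-bromo-3-methoxyphenyl)-5-(4-chloro-3-methoxyphenyl)-3,4-dimethyloxolane
Conditions: Et3SiH, BF3·OEt2, CH2Cl2, −78 to −40 °C
Reagents that add atoms: none
Why: Ionic hydrogenation, in which BF3·OEt2 turns the hemiketal into the 2-aryl oxocarbenium ion and the silane delivers hydride by inside attack on the envelope (on the face of the C3 methyl, opposite the C4 methyl and the C5 aryl), should place ring B trans to the C3 methyl and set C2 as S, while the halogenated aryl groups disfavour benzylic ionisation and epimerisation.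

Step 7
Reactants: 10 ethyl (S)-lactate
Product: 11 ethyl (S)-2-(benzyloxy)propanoate
Conditions: BnOC(=NH)CCl3, TfOH (cat.), cyclohexane/CH2Cl2, rt
Reagents that add atoms: benzyl 2,2,2-trichloroacetimidate, ClC(Cl)(Cl)C(=N)OCc1ccccc1
Why: Acid-catalysed O-benzylation with the trichloroacetimidate uses no base, so the lactate stereocentre is not enolised.

Step 8
Reactants: 11 ethyl (S)-2-(benzyloxy)propanoate
Product: 12 (S)-2-(benzyloxy)-N-methoxy-N-methylpropanamide
Conditions: MeNHOMe·HCl, i-PrMgCl, THF, −20 to 0 °C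
Reagents that add atoms: N,O-dimethylhydroxylamine hydrochloride, CNOC.Cl
Why: Weinreb amide formation from the ester with the magnesium amide at low temperature should leave the α-alkoxy stereocentre intact.

Step 9
Reactants: 13 4-bromo-1,2-dimethoxybenzene; 12 (S)-2-(benzyloxy)-N-methoxy-N-methylpropanamide
Product: 15 (S)-2-(benzyloxy)-1-(3,4-dimethoxyphenyl)propan-1-one, via (3,4-dimethoxyphenyl)magnesium bromide 14 (not isolated)
Conditions: 13, Mg, THF, rt; then 12, 0 °C; 1 M HCl, 0 °C
Reagents that add atoms: none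
Why: Grignard addition to a Weinreb amide stops at the chelated tetrahedral intermediate, so the aryl ketone is released only on cold acidic work-up and the α-stereocentre should not enolise.

Step 10
Reactants: 15 (S)-2-(benzyloxy)-1-(3,4-dimethoxyphenyl)propan-1-one
Product: 16 (1R,2S)-2-(benzyloxy)-1-(3,4-dimethoxyphenyl)propan-1-ol
Conditions: Zn(BH4)2, Et2O, −30 to 0 °C
Reagents that add atoms: none
Why: Chelation-controlled (Cram chelate) reduction, in which zinc bridges the carbonyl and benzyloxy oxygens and hydride enters past the small α-hydrogen, should give the 1,2-anti (erythro) alcohol with C1 as R.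

Step 11
Reactants: 16 (1R,2S)-2-(benzyloxy)-1-(3,4-dimethoxyphenyl)propan-1-ol
Product: 17 {[(1R,2S)-2-(benzyloxy)-1-(3,4-dimethoxyphenyl)propoxy]methoxy}tri(propan-2-yl)silane
Conditions: TOMCl, i-Pr2NEt, Bu4NI (cat.), ClCH2CH2Cl, 0 to 50 °C
Reagents that add atoms: (chloromethoxy)tri(propan-2-yl)silane (TOMCl), CC(C)[Si](OCCl)(C(C)C)C(C)C
Why: Alkylation of the alcohol with the chloromethyl ether, as with SEM or MOM chloride, should give the mixed formaldehyde acetal, a fluoride-labile group that cannot transfer to a neighbouring alkoxide.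

Step 12
Reactants: 17 {[(1R,2S)-2-(benzyloxy)-1-(3,4-dimethoxyphenyl)propoxy]methoxy}tri(propan-2-yl)silane
Product: 18 (1R,2S)-1-(3,4-dimethoxyphenyl)-1-({[tri(propan-2-yl)silyl]oxy}methoxy)propan-2-ol (erythro arm alcohol)
Conditions: H2 (1 atm), Pd(OH)2/C, EtOAc, rt
Reagents that add atoms: none
Why: Neutral hydrogenolysis should cleave the primary O-benzyl ether much faster than the secondary benzylic acetal ether at C1.

Step 13
Reactants: 18 (1R,2S)-1-(3,4-dimethoxyphenyl)-1-({[tri(propan-2-yl)silyl]oxy}methoxy)propan-2-ol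
Product: 19 (1R,2R)-1-(3,4-dimethoxyphenyl)-1-({[tri(propan-2-yl)silyl]oxy}methoxy)propan-2-yl 4-nitrobenzoate
Conditions: 4-nitrobenzoic acid, PPh3, DIAD, toluene, 0 °C to rt
Reagents that add atoms: 4-nitrobenzoic acid, OC(=O)c1ccc(cc1)[N+](=O)[O-]
Why: Mitsunobu esterification proceeds by SN2 attack of the carboxylate on the alkoxyphosphonium ion, so C2 should invert from S to R (erythro to threo).

Step 14
Reactants: 19 (1R,2R)-1-(3,4-dimethoxyphenyl)-1-({[tri(propan-2-yl)silyl]oxy}methoxy)propan-2-yl 4-nitrobenzoate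
Product: 20 (1R,2R)-1-(3,4-dimethoxyphenyl)-1-({[tri(propan-2-yl)silyl]oxy}methoxy)propan-2-ol (threo arm alcohol)
Conditions: K2CO3 (cat.), MeOH, 0 °C to rt
Reagents that add atoms: none
Why: Base-catalysed methanolysis cleaves the ester at the acyl carbon, so the C2–O bond and its configuration are retained and the TOM acetal is untouched.

Step 15
Reactants: 9 (2S,3S,4S,5R)-2-(4-bromo-3-methoxyphenyl)-5-(4-chloro-3-methoxyphenyl)-3,4-dimethyloxolane; 18 erythro arm alcohol; 20 threo arm alcohol
Product: 22 bis-TOM ether of the target (ring B C4–O–C8 erythro arm and ring C C4–O–C8′ threo arm), via ring B monoether chloride 21 (not isolated)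
Conditions: [(η3-C3H5)PdCl]2 (2.5 mol %), RockPhos (7.5 mol %), Cs2CO3, toluene; 18 (1.0 equiv), 80 °C; then 20 (1.5 equiv), 110 °C
Reagents that add atoms: none
Why: Zerovalent palladium carrying the bulky biaryl phosphine inserts into the ring B C–Br bond, the caesium alkoxide of 18 replaces bromide on divalent palladium and C–O reductive elimination gives 21; after 20 is added and the bath is raised, the same cycle runs at the ring C C–Cl bond. The closest known reaction is the palladium-catalysed etherification of electron-rich, ortho-substituted aryl bromides and chlorides with secondary alcohols under RockPhos-type ligands. No ring is closed and no stereocentre is created, because only O–H and C(aryl)–halogen bonds are broken, so C8 (S) and C8′ (R) keep the configuration built into 18 and 20. The step needs site selectivity, which rests on oxidative addition to C–Br being much faster than to C–Cl, helped by the staged addition of the alcohols and the two temperatures. It also needs reductive elimination to outrun β-hydride elimination, which the ligand bulk and the ortho-methoxy group on each halide favour.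

Step 16
Reactants: 22 bis-TOM ether of the target
Product: 23 (1R,2S)-1-(3,4-dimethoxyphenyl)-2-{4-[(2S,3S,4S,5R)-5-(4-{[(1R,2R)-1-(3,4-dimethoxyphenyl)-1-hydroxypropan-2-yl]oxy}-3-methoxyphenyl)-3,4-dimethyloxolan-2-yl]-2-methoxyphenoxy}propan-1-ol (target)
Conditions: Bu4NF, THF, rt; aqueous work-up
Reagents that add atoms: none
Why: Fluoride attacks silicon and the resulting hemiacetal alkoxides lose formaldehyde, so both benzylic alcohols should be released at room temperature under non-acidic conditions that leave the aryl ethers and the oxolane untouched (fluoride cleavage of silyloxymethyl acetals).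

**Compound list**

1 | 4-chloro-3-methoxybenzaldehyde | COc1cc(C=O)ccc1Cl | starting material
2 | (1R,2S)-1-(4-chloro-3-methoxyphenyl)-2-methylbut-3-en-1-ol | O[C@@H](c1ccc(Cl)c(OC)c1)[C@@H](C)C=C | intermediate
3 | (1R,2S)-1-(4-chloro-3-methoxyphenyl)-2-methylbutane-1,4-diol | O[C@@H](c1ccc(Cl)c(OC)c1)[C@@H](C)CCO | intermediate
4 | (4S,5R)-5-(4-chloro-3-methoxyphenyl)-4-methyloxolan-2-one (4,5-cis) | COc1cc(ccc1Cl)[C@@H]2OC(=O)C[C@@H]2C | intermediate
5 | (3S,4S,5R)-5-(4-chloro-3-methoxyphenyl)-3,4-dimethyloxolan-2-one (3,4-trans, 4,5-cis) | COc1cc(ccc1Cl)[C@@H]2OC(=O)[C@@H](C)[C@@H]2C | intermediate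
6 | 1-bromo-4-iodo-2-methoxybenzene | COc1cc(I)ccc1Br | starting material
7 | (4-bromo-3-methoxyphenyl)lithium | COc1cc([Li])ccc1Br | intermediate
8 | (3S,4S,5R)-2-(4-bromo-3-methoxyphenyl)-5-(4-chloro-3-methoxyphenyl)-3,4-dimethyloxolan-2-ol (anomer mixture) | COc1cc(ccc1Br)C2(O)O[C@@H](c3ccc(Cl)c(OC)c3)[C@@H](C)[C@@H]2C | intermediate
9 | (2S,3S,4S,5R)-2-(4-bromo-3-methoxyphenyl)-5-(4-chloro-3-methoxyphenyl)-3,4-dimethyloxolane | COc1cc(ccc1Br)[C@H]2O[C@@H](c3ccc(Cl)c(OC)c3)[C@@H](C)[C@@H]2C | intermediate
10 | ethyl (S)-lactate | C[C@H](O)C(=O)OCC | starting material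
11 | ethyl (S)-2-(benzyloxy)propanoate | C[C@H](OCc1ccccc1)C(=O)OCC | intermediate
12 | (S)-2-(benzyloxy)-N-methoxy-N-methylpropanamide | C[C@H](OCc1ccccc1)C(=O)N(C)OC | intermediate
13 | 4-bromo-1,2-dimethoxybenzene | COc1ccc(Br)cc1OC | starting material
14 | (3,4-dimethoxyphenyl)magnesium bromide | COc1ccc([Mg]Br)cc1OC | intermediate
15 | (S)-2-(benzyloxy)-1-(3,4-dimethoxyphenyl)propan-1-one | C[C@H](OCc1ccccc1)C(=O)c1ccc(OC)c(OC)c1 | intermediate
16 | (1R,2S)-2-(benzyloxy)-1-(3,4-dimethoxyphenyl)propan-1-ol | C[C@H](OCc1ccccc1)[C@H](O)c1ccc(OC)c(OC)c1 | intermediate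
17 | {[(1R,2S)-2-(benzyloxy)-1-(3,4-dimethoxyphenyl)propoxy]methoxy}tri(propan-2-yl)silane | C[C@H](OCc1ccccc1)[C@H](OCO[Si](C(C)C)(C(C)C)C(C)C)c1ccc(OC)c(OC)c1 | intermediate
18 | (1R,2S)-1-(3,4-dimethoxyphenyl)-1-({[tri(propan-2-yl)silyl]oxy}methoxy)propan-2-ol | O[C@@H](C)[C@H](OCO[Si](C(C)C)(C(C)C)C(C)C)c1ccc(OC)c(OC)c1 | intermediate
19 | (1R,2R)-1-(3,4-dimethoxyphenyl)-1-({[tri(propan-2-yl)silyl]oxy}methoxy)propan-2-yl 4-nitrobenzoate | O=C(O[C@H](C)[C@H](OCO[Si](C(C)C)(C(C)C)C(C)C)c1ccc(OC)c(OC)c1)c1ccc(cc1)[N+](=O)[O-] | intermediate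
20 | (1R,2R)-1-(3,4-dimethoxyphenyl)-1-({[tri(propan-2-yl)silyl]oxy}methoxy)propan-2-ol | O[C@H](C)[C@H](OCO[Si](C(C)C)(C(C)C)C(C)C)c1ccc(OC)c(OC)c1 | intermediate
21 | ring B monoether chloride: 9 with the ring B bromine replaced by the (1R,2S) arm bound through O–C8, ring C chloride intact | COc1cc(ccc1O[C@@H](C)[C@H](OCO[Si](C(C)C)(C(C)C)C(C)C)c2ccc(OC)c(OC)c2)[C@H]3O[C@@H](c4ccc(Cl)c(OC)c4)[C@@H](C)[C@@H]3C | intermediate
22 | bis-TOM ether of the target | COc1cc(ccc1O[C@@H](C)[C@H](OCO[Si](C(C)C)(C(C)C)C(C)C)c2ccc(OC)c(OC)c2)[C@H]3O[C@@H](c4ccc(O[C@H](C)[C@H](OCO[Si](C(C)C)(C(C)C)C(C)C)c5ccc(OC)c(OC)c5)c(OC)c4)[C@@H](C)[C@@H]3C | intermediate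
23 | CNP0116650.9 | COc1ccc([C@@H](O)[C@H](C)Oc2ccc([C@H]3O[C@@H](c4ccc(O[C@H](C)[C@H](O)c5ccc(OC)c(OC)c5)c(OC)c4)[C@@H](C)[C@@H]3C)cc2OC)cc1OC | target

**Step count and risks**

Total step count: 16. Longest linear sequence: 10 steps (ethyl (S)-lactate 10 through 11, 12, 15, 16, 17, 18, 19, 20 and 22 to 23).

Steps most likely to fail:

1. Step 15. The palladium alkoxide of a branched secondary alcohol may undergo β-hydride elimination (reducing the aryl halide) faster than C–O reductive elimination, and the two arms may exchange sites if the bromide is not fully consumed before the second alcohol is added. The fallback sets out from 9 and returns at 22, passing through 21; it forms the O–C8 bonds by Mitsunobu etherification with inversion, so the arms are used in exchanged roles. Bromide-selective Miyaura borylation of 9 (Pd(dppf)Cl2, B2pin2, KOAc, dioxane, 80 °C) would give the ring B pinacol boronate F1, and NaBO3·4H2O in THF/H2O the ring B phenol F2. Mitsunobu reaction of F2 with the threo alcohol 20 (PPh3, DIAD, toluene) inverts C8 to S and gives 21. Borylation of the chloride of 21 (Pd2(dba)3, XPhos, B2pin2, KOAc, dioxane, 100 °C) would give the ring C pinacol boronate F3, oxidation the ring C phenol F4, and a second Mitsunobu reaction with the erythro alcohol 18 (inversion to 8′R) returns to 22.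

2. Step 13. SN2 displacement at the hindered C2 may be slow, and elimination or participation by the neighbouring aryl group or acetal oxygen may compete, eroding the inversion. The fallback sets out from 18 and returns at 20 by oxidation and reduction in place of displacement. Dess–Martin periodinane (NaHCO3, CH2Cl2) would give (1R)-1-(3,4-dimethoxyphenyl)-1-({[tri(propan-2-yl)silyl]oxy}methoxy)propan-2-one F5, used at once to avoid α-epimerisation. Felkin–Anh reduction with LiBH(s-Bu)3 (THF, −78 °C), hydride entering anti to the α-acetal oxygen, should give the 1,2-syn (threo) alcohol 20.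

3. Step 5. The aryllithium may enolise the α-methyl lactone (returning or C3-epimerising 5), scramble halogen with aryl bromide present, or add twice. The fallback sets out from 5 and returns at 8 through an open-chain Weinreb amide and a Grignard reagent. AlMe3 and MeNHOMe·HCl (CH2Cl2) would open the lactone to the hydroxy Weinreb amide F6, and Et3SiOTf/2,6-lutidine would give its triethylsilyl ether F7. The arylmagnesium chloride F8, made from 6 by iodine–magnesium exchange with i-PrMgCl·LiCl at −20 °C, would add to F7 to give the aryl ketone F9. Bu4NF/AcOH then removes the silyl group and the hydroxy ketone closes to 8.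

**Further compounds**

F1 | step 15 | 2-{4-[(2S,3S,4S,5R)-5-(4-chloro-3-methoxyphenyl)-3,4-dimethyloxolan-2-yl]-2-methoxyphenyl}-4,4,5,5-tetramethyl-1,3,2-dioxaborolane | COc1cc(ccc1B5OC(C)(C)C(C)(C)O5)[C@H]2O[C@@H](c3ccc(Cl)c(OC)c3)[C@@H](C)[C@@H]2C
F2 | step 15 | 4-[(2S,3S,4S,5R)-5-(4-chloro-3-methoxyphenyl)-3,4-dimethyloxolan-2-yl]-2-methoxyphenol | COc1cc(ccc1O)[C@H]2O[C@@H](c3ccc(Cl)c(OC)c3)[C@@H](C)[C@@H]2C
F3 | step 15 | ring C pinacol boronate of 21 (chlorine replaced by the dioxaborolanyl group) | COc1cc(ccc1O[C@@H](C)[C@H](OCO[Si](C(C)C)(C(C)C)C(C)C)c2ccc(OC)c(OC)c2)[C@H]3O[C@@H](c4ccc(B5OC(C)(C)C(C)(C)O5)c(OC)c4)[C@@H](C)[C@@H]3C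
F4 | step 15 | ring C phenol of 21 (chlorine replaced by hydroxyl) | COc1cc(ccc1O[C@@H](C)[C@H](OCO[Si](C(C)C)(C(C)C)C(C)C)c2ccc(OC)c(OC)c2)[C@H]3O[C@@H](c4ccc(O)c(OC)c4)[C@@H](C)[C@@H]3C
F5 | step 13 | (1R)-1-(3,4-dimethoxyphenyl)-1-({[tri(propan-2-yl)silyl]oxy}methoxy)propan-2-one | CC(=O)[C@H](OCO[Si](C(C)C)(C(C)C)C(C)C)c1ccc(OC)c(OC)c1
F6 | step 5 | (2S,3S,4R)-4-(4-chloro-3-methoxyphenyl)-4-hydroxy-N-methoxy-N,2,3-trimethylbutanamide | CON(C)C(=O)[C@@H](C)[C@H](C)[C@@H](O)c1ccc(Cl)c(OC)c1
F7 | step 5 | (2S,3S,4R)-4-(4-chloro-3-methoxyphenyl)-N-methoxy-N,2,3-trimethyl-4-(triethylsilyloxy)butanamide | CON(C)C(=O)[C@@H](C)[C@H](C)[C@@H](O[Si](CC)(CC)CC)c1ccc(Cl)c(OC)c1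
F8 | step 5 | (4-bromo-3-methoxyphenyl)magnesium chloride | COc1cc([Mg]Cl)ccc1Br
F9 | step 5 | (2S,3S,4R)-1-(4-bromo-3-methoxyphenyl)-4-(4-chloro-3-methoxyphenyl)-2,3-dimethyl-4-(triethylsilyloxy)butan-1-one | COc1cc(ccc1Br)C(=O)[C@@H](C)[C@H](C)[C@@H](O[Si](CC)(CC)CC)c2ccc(Cl)c(OC)c2
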